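## Retrosynthetic overview

1. Target 64 ⇐ double oxidation and desilylation of 62 ⇐ Negishi sp2–sp2 coupling at C13–C14 of West alkenyl iodide 33 (C1–C13) with the alkenylzinc from East iodide 59 (C14–C24); each half carries 19 of the 38 non-hydrogen atoms.
2. 33 ⇐ E-selective Wittig reaction (C6=C7) of lactol-acetal aldehyde 29 with tributylphosphonium salt 16; 16 ⇐ Evans propargylation (C10), hydrozirconation–iodination, Still–Gennari olefination (8Z).
3. 29 ⇐ ring A (dihydropyran) by ring-closing metathesis of a mixed acrolein acetal built on a Brown anti-crotylation product (C4, C5); the lactone oxidation level is restored after the Wittig step.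
4. 59 ⇐ hydrozirconation–iodination of a methylalkyne ⇐ Marshall anti-propargylation (C16) of aldehyde 50; ring B (tetrahydrofuran) by Sharpless epoxidation and 5-exo epoxide opening (C22), Roush anti-crotylboration (C18, C19), Evans alkylation (C20).
5. Ring order: ring A is closed inside the West half (step 15), ring B inside the East half (step 29), both before the fragment union (step 39).

Assumption: the target is taken exactly as the SMILES encodes it, in polyketide numbering from lactone carbonyl C1 to aldehyde C24: 4S,5R,10R,16R,18R,19R,20R,22R and 6E,8Z,12E,14E. The acetal carbon C1 of 26–29, 31 and 32 is carried as an epimer mixture (removed in step 20), the C17 carbinol configuration is immaterial (oxidised in step 41), and the tartrate crotylboronate of step 27 is treated as a stock reagent kept as a toluene solution.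

## Route

**Shared auxiliary imide**

Step 1
Reactants: 1 propanoyl chloride
Product: 2 (4S)-4-benzyl-3-propanoyl-1,3-oxazolidin-2-one
Conditions: (S)-4-benzyl-1,3-oxazolidin-2-one, Et3N, DMAP (cat.), CH2Cl2, 0 °C → rt
Reagents that add atoms: (S)-4-benzyl-1,3-oxazolidin-2-one, O=C1N[C@@H](Cc2ccccc2)CO1
Why: DMAP-catalysed N-acylation of the Evans auxiliary gives the propionimide that serves both asymmetric alkylations (steps 2 and 24); no stereocentre is formed.

**West half, C7–C13 phosphonium salt**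

Step 2
Reactants: 2 (4S)-4-benzyl-3-propanoyl-1,3-oxazolidin-2-one; 3 3-bromoprop-1-yne
Product: 5 (4S)-4-benzyl-3-[(2R)-2-methylpent-4-ynoyl]-1,3-oxazolidin-2-one, via sodium enolate 4 (not isolated)
Conditions: NaN(SiMe3)2, THF, −78 °C; then 3, −78 → −40 °C
Reagents that add atoms: none
Why: Evans asymmetric alkylation, in which the chelated sodium (Z)-enolate is alkylated on the face opposite the benzyl group and so sets C10 (2R in 5).

Step 3
Reactants: 5 (4S)-4-benzyl-3-[(2R)-2-methylpent-4-ynoyl]-1,3-oxazolidin-2-one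
Product: 6 (2R)-2-methylpent-4-yn-1-ol
Conditions: LiBH4, MeOH (1 equiv), Et2O, 0 °C
Reagents that add atoms: none
Why: Reductive cleavage of the imide frees the primary alcohol and the recoverable auxiliary without touching the alkyne or epimerising C10.

Step 4
Reactants: 6 (2R)-2-methylpent-4-yn-1-ol
Product: 8 (2R,4E)-5-iodo-2-methylpent-4-en-1-ol, via alkenylzirconocene 7 (not isolated)
Conditions: Cp2Zr(H)Cl (2.3 equiv), THF, rt; then I2, 0 °C
Reagents that add atoms: iodine, II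
Why: Schwartz hydrozirconation (first equivalent consumed by the hydroxyl) adds Zr–H syn with zirconium at the terminal carbon, and iodinolysis with retention gives the (E)-alkenyl iodide C12=C13.

Step 5
Reactants: 8 (2R,4E)-5-iodo-2-methylpent-4-en-1-ol
Product: 9 (2R,4E)-5-iodo-2-methylpent-4-enal
Conditions: Dess–Martin periodinane, pyridine, CH2Cl2, 0 °C → rt; used crude
Reagents that add atoms: none
Why: Buffered Dess–Martin oxidation gives the α-branched aldehyde without epimerising C10 or disturbing the alkenyl iodide.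

Step 6
Reactants: 10 iodoethane
Product: 11 methyl 2-[bis(2,2,2-trifluoroethoxy)phosphoryl]butanoate (racemic)
Conditions: methyl bis(2,2,2-trifluoroethyl)phosphonoacetate, KOtBu, THF, 0 °C; then 10, 0 °C → rt
Reagents that add atoms: methyl bis(2,2,2-trifluoroethyl)phosphonoacetate, COC(=O)CP(=O)(OCC(F)(F)F)OCC(F)(F)F
Why: SN2 C-ethylation of the stabilised phosphonate carbanion installs the future C8 ethyl branch on the Still–Gennari reagent.

Step 7
Reactants: 9 (2R,4E)-5-iodo-2-methylpent-4-enal; 11 methyl 2-[bis(2,2,2-trifluoroethoxy)phosphoryl]butanoate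
Product: 13 methyl (2Z,4R,6E)-2-ethyl-7-iodo-4-methylhepta-2,6-dienoate, via potassium phosphonate carbanion 12 (not isolated)
Conditions: KN(SiMe3)2, 18-crown-6, THF, −78 °C; then 9, −78 °C
Reagents that add atoms: none
Why: Still–Gennari olefination, where fast collapse of the kinetic adduct of the electron-poor phosphonate gives the (Z)-trisubstituted enoate (ester cis to C10), i.e. the 8Z geometry.

Step 8
Reactants: 13 methyl (2Z,4R,6E)-2-ethyl-7-iodo-4-methylhepta-2,6-dienoate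
Product: 14 (2Z,4R,6E)-2-ethyl-7-iodo-4-methylhepta-2,6-dien-1-ol
Conditions: i-Bu2AlH (2.5 equiv), CH2Cl2, −78 °C; aqueous potassium sodium tartrate work-up
Reagents that add atoms: none
Why: 1,2-Reduction of the enoate by i-Bu2AlH gives the allylic alcohol with both alkene geometries intact.

Step 9
Reactants: 14 (2Z,4R,6E)-2-ethyl-7-iodo-4-methylhepta-2,6-dien-1-ol
Product: 15 (1E,4R,5Z)-6-(bromomethyl)-1-iodo-4-methylocta-1,5-diene
Conditions: CBr4, PPh3, CH2Cl2, 0 °C
Reagents that add atoms: tetrabromomethane, BrC(Br)(Br)Br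
Why: Appel bromination replaces the primary allylic hydroxyl by SN2 under neutral conditions, so the (Z)-alkene does not isomerise.

Step 10
Reactants: 15 (1E,4R,5Z)-6-(bromomethyl)-1-iodo-4-methylocta-1,5-diene
Product: 16 tributyl[(2Z,4R,6E)-2-ethyl-7-iodo-4-methylhepta-2,6-dien-1-yl]phosphonium bromide
Conditions: PBu3, MeCN, rt
Reagents that add atoms: tributylphosphine, CCCCP(CCCC)CCCC
Why: SN2 quaternisation of the allylic bromide gives the trialkylphosphonium salt needed for an E-selective Wittig reaction.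

**West half, C1–C6 aldehyde (ring A)**

Step 11
Reactants: 17 (2Z)-but-2-ene-1,4-diol
Product: 18 (2Z)-1,4-bis[(tert-butyldimethylsilyl)oxy]but-2-ene
Conditions: TBSCl (2.2 equiv), imidazole, CH2Cl2, rt
Reagents that add atoms: tert-butyldimethylsilyl chloride, CC(C)(C)[Si](C)(C)Cl
Why: Imidazole-mediated silylation protects both hydroxyls of the symmetrical diol.

Step 12
Reactants: 18 (2Z)-1,4-bis[(tert-butyldimethylsilyl)oxy]but-2-ene
Product: 20 [(tert-butyldimethylsilyl)oxy]acetaldehyde (2 equiv), via ozonide 19 (not isolated)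
Conditions: O3, CH2Cl2, −78 °C; then PPh3, −78 °C → rt
Reagents that add atoms: ozone, [O-][O+]=O
Why: Ozonolysis with reductive work-up cleaves the symmetrical alkene into two equivalents of the C5–C6 aldehyde.

Step 13
Reactants: 20 [(tert-butyldimethylsilyl)oxy]acetaldehyde; 21 (E)-but-2-ene
Product: 24 (2S,3S)-1-[(tert-butyldimethylsilyl)oxy]-3-methylpent-4-en-2-ol, via (E)-crotylpotassium 22 (not isolated), via (E)-crotyldiisopinocampheylborane 23 (not isolated)
Conditions: 21, KOtBu, n-BuLi, THF, −78 → −45 °C; (−)-Ipc2BOMe (from (+)-α-pinene), −78 °C; BF3·OEt2; then 20, −78 °C; then NaOH, H2O2, rt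
Reagents that add atoms: none
Why: Brown crotylboration through a chair Zimmerman–Traxler transition state, where the (E)-crotyl geometry gives the anti adduct and the (−)-Ipc2B ligands direct attack on the Si face of the aldehyde, setting C4 (S) and C5 (R) of the target.

Step 14
Reactants: 24 (2S,3S)-1-[(tert-butyldimethylsilyl)oxy]-3-methylpent-4-en-2-ol; 25 3,3-dimethoxyprop-1-ene
Product: 26 tert-butyl{[(2S,3S)-2-[(1-methoxyprop-2-en-1-yl)oxy]-3-methylpent-4-en-1-yl]oxy}dimethylsilane (acetal epimers)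
Conditions: 25 (excess), PPTS (cat.), toluene, 40 °C, reduced pressure
Reagents that add atoms: none
Why: Acid-catalysed transacetalisation, driven by removal of methanol, attaches the C1–C3 acrolein unit to the C5 oxygen as a mixed acetal.

Step 15
Reactants: 26 mixed acetal
Product: 27 tert-butyl{[(2S,3S)-6-methoxy-3-methyl-3,6-dihydro-2H-pyran-2-yl]methoxy}dimethylsilane (anomer mixture)
Conditions: first-generation Grubbs catalyst RuCl2(PCy3)2(=CHPh) (5 mol %), CH2Cl2, 40 °C
Reagents that add atoms: none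
Why: Ring-closing metathesis of the two terminal vinyl groups closes ring A (C2=C3) with loss of ethene and leaves the trans C4/C5 stereocentres untouched.

Step 16
Reactants: 27 silyl ether
Product: 28 [(2S,3S)-6-methoxy-3-methyl-3,6-dihydro-2H-pyran-2-yl]methanol
Conditions: Bu4NF, THF, 0 °C
Reagents that add atoms: none
Why: Fluoride cleaves the primary silyl ether while the acid-labile cyclic acetal survives the basic medium.

Step 17
Reactants: 28 [(2S,3S)-6-methoxy-3-methyl-3,6-dihydro-2H-pyran-2-yl]methanol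
Product: 29 (2S,3S)-6-methoxy-3-methyl-3,6-dihydro-2H-pyran-2-carbaldehyde
Conditions: Dess–Martin periodinane, pyridine, CH2Cl2, 0 °C; used at once
Reagents that add atoms: none
Why: Buffered Dess–Martin oxidation gives the C6 aldehyde without acid that would open the acetal or epimerise C5.

**West half, union and lactone**

Step 18
Reactants: 16 phosphonium bromide; 29 (2S,3S)-6-methoxy-3-methyl-3,6-dihydro-2H-pyran-2-carbaldehyde
Product: 31 (2R,3S)-2-[(1E,3Z,5R,7E)-3-ethyl-8-iodo-5-methylocta-1,3,7-trien-1-yl]-6-methoxy-3-methyl-3,6-dihydro-2H-pyran, via phosphonium ylide 30 (not isolated)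
Conditions: KOtBu, toluene, 0 °C; then 29, 0 °C → rt
Reagents that add atoms: none
Why: Wittig olefination with an allylic trialkylphosphonium ylide, a semi-stabilised ylide class that gives the (E)-alkene (C6=C7) and keeps the 8Z geometry.

Step 19
Reactants: 31 methyl acetal
Product: 32 (5S,6R)-6-[(1E,3Z,5R,7E)-3-ethyl-8-iodo-5-methylocta-1,3,7-trien-1-yl]-5-methyl-5,6-dihydro-2H-pyran-2-ol (anomer mixture)
Conditions: PPTS, acetone/H2O (4:1), rt
Reagents that add atoms: water, O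
Why: Mild acid hydrolysis of the allylic acetal gives the lactol without isomerising the (E,Z)-diene.

Step 20
Reactants: 32 lactol
Product: 33 (5S,6R)-6-[(1E,3Z,5R,7E)-3-ethyl-8-iodo-5-methylocta-1,3,7-trien-1-yl]-5-methyl-5,6-dihydro-2H-pyran-2-one
Conditions: Dess–Martin periodinane, pyridine, CH2Cl2, 0 °C → rt
Reagents that add atoms: none
Why: Oxidation of the lactol gives the α,β-unsaturated δ-lactone and completes the West half (C1–C13).

**East half, allylic bromide**

Step 21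
Reactants: 34 3-methylbut-2-en-1-ol
Product: 35 tert-butyldimethyl[(3-methylbut-2-en-1-yl)oxy]silane
Conditions: TBSCl, imidazole, CH2Cl2, rt
Reagents that add atoms: tert-butyldimethylsilyl chloride, CC(C)(C)[Si](C)(C)Cl
Why: Silylation protects the future C24 hydroxyl.

Step 22
Reactants: 35 silyl prenyl ether
Product: 36 (2E)-4-[(tert-butyldimethylsilyl)oxy]-2-methylbut-2-en-1-ol
Conditions: SeO2 (0.2 equiv), t-BuOOH, CH2Cl2, rt; then NaBH4, MeOH, 0 °C
Reagents that add atoms: tert-butyl hydroperoxide, CC(C)(C)OO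
Why: Selenium dioxide allylic oxidation (ene reaction then [2,3]-shift) attacks the (E)-methyl of the trisubstituted alkene and gives the (E)-allylic alcohol, with NaBH4 returning any over-oxidised enal.

Step 23
Reactants: 36 (2E)-4-[(tert-butyldimethylsilyl)oxy]-2-methylbut-2-en-1-ol
Product: 37 {[(2E)-4-bromo-3-methylbut-2-en-1-yl]oxy}(tert-butyl)dimethylsilane
Conditions: CBr4, PPh3, CH2Cl2, 0 °C
Reagents that add atoms: tetrabromomethane, BrC(Br)(Br)Br
Why: Appel bromination gives the primary allylic bromide with the (E)-alkene retained.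

**East half, main line (ring B and C14–C24)**

Step 24
Reactants: 2 (4S)-4-benzyl-3-propanoyl-1,3-oxazolidin-2-one; 37 {[(2E)-4-bromo-3-methylbut-2-en-1-yl]oxy}(tert-butyl)dimethylsilane
Product: 39 (4S)-4-benzyl-3-[(2R,4E)-6-[(tert-butyldimethylsilyl)oxy]-2,4-dimethylhex-4-enoyl]-1,3-oxazolidin-2-one, via lithium enolate 38 (not isolated)
Conditions: LiN(iPr)2, THF, −78 °C; then 37, −78 → 0 °C
Reagents that add atoms: none
Why: Evans asymmetric alkylation, in which the chelated lithium (Z)-enolate, reactive enough toward an allylic bromide at 0 °C, is attacked on the face opposite the benzyl group and so sets C20 (R).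

Step 25
Reactants: 39 alkylated imide
Product: 40 (2R,4E)-6-[(tert-butyldimethylsilyl)oxy]-2,4-dimethylhex-4-en-1-ol
Conditions: LiBH4, MeOH (1 equiv), THF, 0 °C
Reagents that add atoms: none
Why: Reductive removal of the auxiliary gives the C19 alcohol without epimerisation.

Step 26
Reactants: 40 (2R,4E)-6-[(tert-butyldimethylsilyl)oxy]-2,4-dimethylhex-4-en-1-ol
Product: 41 (2R,4E)-6-[(tert-butyldimethylsilyl)oxy]-2,4-dimethylhex-4-enal
Conditions: Dess–Martin periodinane, pyridine, CH2Cl2, 0 °C; used crude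
Reagents that add atoms: none
Why: Mild oxidation gives the α-methyl aldehyde (C19) for crotylation.

Step 27
Reactants: 41 (2R,4E)-6-[(tert-butyldimethylsilyl)oxy]-2,4-dimethylhex-4-enal
Product: 42 (3S,4R,5R,7E)-9-[(tert-butyldimethylsilyl)oxy]-3,5,7-trimethylnona-1,7-dien-4-ol
Conditions: (R,R)-diisopropyl tartrate (E)-crotylboronate (1.5 equiv, toluene stock solution), 4 Å MS, toluene, −78 °C; then 1 M aq NaOH, 0 °C → rt; chromatography
Reagents that add atoms: diisopropyl (4R,5R)-2-[(2E)-but-2-en-1-yl]-1,3,2-dioxaborolane-4,5-dicarboxylate, C/C=C/CB1O[C@@H](C(=O)OC(C)C)[C@H](C(=O)OC(C)C)O1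
Why: Roush tartrate crotylboration through a chair Zimmerman–Traxler transition state, where the (E)-crotyl geometry gives the C18/C19 anti relationship and the (R,R)-tartrate directs attack on the Si face of the aldehyde (4R carbinol), a reagent-controlled pairing that runs against the modest Felkin bias of the α-methyl aldehyde, so the anti,anti C18–C20 triad is the major isomer (about 85:15 expected) and the minor 4,5-syn isomer is removed by chromatography.

Step 28
Reactants: 42 silyl ether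
Product: 43 (2E,5R,6R,7S)-3,5,7-trimethylnona-2,8-diene-1,6-diol
Conditions: Bu4NF, THF, 0 °C → rt
Reagents that add atoms: none
Why: Fluoride desilylation unmasks the allylic alcohol that directs the asymmetric epoxidation.

Step 29
Reactants: 43 (2E,5R,6R,7S)-3,5,7-trimethylnona-2,8-diene-1,6-diol
Product: 45 (1S)-1-[(2R,4R,5R)-5-[(2S)-but-3-en-2-yl]-2,4-dimethyloxolan-2-yl]ethane-1,2-diol, via epoxy alcohol 44 (not isolated)
Conditions: Ti(OiPr)4 (10 mol %), L-(+)-diethyl tartrate (12 mol %), t-BuOOH, 4 Å MS, CH2Cl2, −20 °C; then CSA (cat.), 0 °C → rt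
Reagents that add atoms: tert-butyl hydroperoxide, CC(C)(C)OO
Why: Katsuki–Sharpless epoxidation with L-(+)-tartrate gives the (22S,23S)-epoxide (same sense as geraniol), and acid-promoted 5-exo opening by the C19 hydroxyl at the tertiary carbon with inversion closes ring B and sets C22 (R).

Step 30
Reactants: 45 diol
Product: 46 (1S)-2-[(tert-butyldimethylsilyl)oxy]-1-[(2R,4R,5R)-5-[(2S)-but-3-en-2-yl]-2,4-dimethyloxolan-2-yl]ethan-1-ol
Conditions: TBSCl (1.05 equiv), imidazole, CH2Cl2, 0 °C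
Reagents that add atoms: tert-butyldimethylsilyl chloride, CC(C)(C)[Si](C)(C)Cl
Why: The primary C24 hydroxyl is silylated selectively over the hindered secondary C23 hydroxyl.

Step 31
Reactants: 46 mono-silyl ether
Product: 47 O-{(1S)-2-[(tert-butyldimethylsilyl)oxy]-1-[(2R,4R,5R)-5-[(2S)-but-3-en-2-yl]-2,4-dimethyloxolan-2-yl]ethyl} 1H-imidazole-1-carbothioate
Conditions: 1,1′-thiocarbonyldiimidazole, DMAP (cat.), toluene, 90 °C
Reagents that add atoms: 1,1′-thiocarbonyldiimidazole, S=C(n1ccnc1)n1ccnc1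
Why: Neutral thioacylation of the C23 hydroxyl avoids the 1,2-silyl migration that an alkoxide would trigger.

Step 32
Reactants: 47 thiocarbonylimidazolide
Product: 48 tert-butyl{2-[(2R,4R,5R)-5-[(2S)-but-3-en-2-yl]-2,4-dimethyloxolan-2-yl]ethoxy}dimethylsilane
Conditions: Bu3SnH, AIBN (cat.), toluene, 100 °C
Reagents that add atoms: none
Why: Barton–McCombie radical deoxygenation removes the C23 oxygen, and the secondary radical is reduced faster than it can attack the ring or the remote vinyl group.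

Step 33
Reactants: 48 alkene
Product: 50 (2R)-2-[(2R,3R,5R)-5-{2-[(tert-butyldimethylsilyl)oxy]ethyl}-3,5-dimethyloxolan-2-yl]propanal, via ozonide 49 (not isolated)
Conditions: O3, CH2Cl2, −78 °C; then PPh3, −78 °C → rt; used crude
Reagents that add atoms: ozone, [O-][O+]=O
Why: Ozonolysis with reductive work-up converts the crotyl-derived vinyl group into the C17 aldehyde under neutral conditions that do not epimerise C18.

Step 34
Reactants: 51 (2S)-but-3-yn-2-ol
Product: 52 (2S)-but-3-yn-2-yl methanesulfonate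
Conditions: MsCl, Et3N, CH2Cl2, −78 °C
Reagents that add atoms: methanesulfonyl chloride, CS(=O)(=O)Cl
Why: O-Sulfonylation with retention gives the enantiopure propargylic mesylate for the Marshall reaction.

Step 35
Reactants: 50 (2R)-2-[(2R,3R,5R)-5-{2-[(tert-butyldimethylsilyl)oxy]ethyl}-3,5-dimethyloxolan-2-yl]propanal; 52 (2S)-but-3-yn-2-yl methanesulfonate
Product: 54 (2S,3R,4R)-2-[(2R,3R,5R)-5-{2-[(tert-butyldimethylsilyl)oxy]ethyl}-3,5-dimethyloxolan-2-yl]-4-methylhex-5-yn-3-ol, via allenylzinc 53 (not isolated)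
Conditions: Pd(OAc)2 (5 mol %), PPh3 (5 mol %), Et2Zn (3 equiv), THF, −78 → −20 °C
Reagents that add atoms: none
Why: Marshall propargylation, in which anti SN2′ attack of zerovalent palladium and transmetalation give an (M)-allenylzinc that adds through a cyclic SE2′ transition state to give the anti adduct with C16 (R), Felkin-matched with C18, and with a C17 carbinol that is later oxidised.

Step 36
Reactants: 54 alkynol
Product: 55 triethyl{[(2R,3R,4R)-2-[(2R,3R,5R)-5-{2-[(tert-butyldimethylsilyl)oxy]ethyl}-3,5-dimethyloxolan-2-yl]-4-methylhex-5-yn-3-yl]oxy}silane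
Conditions: TESOTf, 2,6-lutidine, CH2Cl2, −78 °C
Reagents that add atoms: triethylsilyl trifluoromethanesulfonate, CC[Si](CC)(CC)OS(=O)(=O)C(F)(F)F
Why: The silyl triflate protects the hindered C17 hydroxyl as an easily removed triethylsilyl ether.

Step 37
Reactants: 55 terminal alkyne
Product: 57 triethyl{[(2R,3R,4R)-2-[(2R,3R,5R)-5-{2-[(tert-butyldimethylsilyl)oxy]ethyl}-3,5-dimethyloxolan-2-yl]-4-methylhept-5-yn-3-yl]oxy}silane, via lithium acetylide 56 (not isolated)
Conditions: n-BuLi, THF, −78 °C; then MeI, −78 °C → rt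
Reagents that add atoms: iodomethane, CI
Why: Methylation of the lithium acetylide adds the C14 methyl carbon.

Step 38
Reactants: 57 methylalkyne
Product: 59 triethyl{[(2R,3R,4R,5E)-2-[(2R,3R,5R)-5-{2-[(tert-butyldimethylsilyl)oxy]ethyl}-3,5-dimethyloxolan-2-yl]-6-iodo-4-methylhept-5-en-3-yl]oxy}silane, via alkenylzirconocene 58 (not isolated)
Conditions: Cp2Zr(H)Cl (2.5 equiv), THF, 50 °C; then I2, THF, 0 °C
Reagents that add atoms: iodine, II
Why: Hydrozirconation under equilibrating conditions places zirconium on the less hindered C14 (syn addition), and iodinolysis with retention gives the (E)-trisubstituted alkenyl iodide.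

**Fragment union and end game**

Step 39
Reactants: 59 East alkenyl iodide; 33 West alkenyl iodide
Product: 62 (5S,6R)-6-[(1E,3Z,5R,7E,9E,11R,12R,13R)-13-[(2R,3R,5R)-5-{2-[(tert-butyldimethylsilyl)oxy]ethyl}-3,5-dimethyloxolan-2-yl]-3-ethyl-5,9,11-trimethyl-12-[(triethylsilyl)oxy]tetradeca-1,3,7,9-tetraen-1-yl]-5-methyl-5,6-dihydro-2H-pyran-2-one, via alkenyllithium 60 (not isolated), via alkenylzinc chloride 61 (not isolated)
Conditions: 59, t-BuLi (2.05 equiv), Et2O, −78 °C; ZnCl2, THF, −78 → 0 °C; then 33, Pd(PPh3)4 (5 mol %), THF, rt, dark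
Reagents that add atoms: none
Why: Negishi sp2–sp2 coupling, in which iodine–lithium exchange, transmetalation to zinc and palladium-catalysed coupling all proceed with retention, forges C13–C14 as the (12E,14E)-diene while the organozinc leaves the lactone untouched.

Step 40
Reactants: 62 bis-silyl ether
Product: 63 (5S,6R)-6-[(1E,3Z,5R,7E,9E,11R,12R,13S)-3-ethyl-12-hydroxy-13-[(2R,3R,5R)-5-(2-hydroxyethyl)-3,5-dimethyloxolan-2-yl]-5,9,11-trimethyltetradeca-1,3,7,9-tetraen-1-yl]-5-methyl-5,6-dihydro-2H-pyran-2-one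
Conditions: HF·pyridine, pyridine, THF, 0 °C → rt
Reagents that add atoms: none
Why: Buffered fluoride removes both silyl ethers without opening the lactone or isomerising the polyene.

Step 41
Reactants: 63 diol
Product: 64 target, (5S,6R)-6-[(1E,3Z,5R,7E,9E,11R,13R)-3-ethyl-5,9,11-trimethyl-13-[(2R,3R,5R)-3,5-dimethyl-5-(2-oxoethyl)oxolan-2-yl]-12-oxotetradeca-1,3,7,9-tetraen-1-yl]-5-methyl-5,6-dihydro-2H-pyran-2-one
Conditions: Dess–Martin periodinane (3 equiv), pyridine, CH2Cl2, 0 °C → rt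
Reagents that add atoms: none
Why: Dess–Martin oxidation under near-neutral conditions turns the C17 carbinol into the ketone and the C24 alcohol into the aldehyde without epimerising C16/C18 or opening ring B by β-elimination.

## Compound list

1 | propanoyl chloride | CCC(=O)Cl | starting material
2 | (4S)-4-benzyl-3-propanoyl-1,3-oxazolidin-2-one | CCC(=O)N1[C@@H](Cc2ccccc2)COC1=O | intermediate
3 | 3-bromoprop-1-yne | C#CCBr | starting material
4 | sodium (Z)-enolate of 2 (not isolated) | C/C=C(\[O-])N1[C@@H](Cc2ccccc2)COC1=O.[Na+] | intermediate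
5 | (4S)-4-benzyl-3-[(2R)-2-methylpent-4-ynoyl]-1,3-oxazolidin-2-one | C#CC[C@@H](C)C(=O)N1[C@@H](Cc2ccccc2)COC1=O | intermediate
6 | (2R)-2-methylpent-4-yn-1-ol | C#CC[C@@H](C)CO | intermediate
7 | (E)-alkenylzirconocene chloride of 6 with the oxygen as zirconocene alkoxide (not isolated) | C[C@@H](CO[Zr](Cl)(C1C=CC=C1)C1C=CC=C1)C/C=C/[Zr](Cl)(C1C=CC=C1)C1C=CC=C1 | intermediate
8 | (2R,4E)-5-iodo-2-methylpent-4-en-1-ol | I/C=C/C[C@@H](C)CO | intermediate
9 | (2R,4E)-5-iodo-2-methylpent-4-enal | I/C=C/C[C@@H](C)C=O | intermediate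
10 | iodoethane | CCI | starting material
11 | methyl 2-[bis(2,2,2-trifluoroethoxy)phosphoryl]butanoate (racemic) | CCC(C(=O)OC)P(=O)(OCC(F)(F)F)OCC(F)(F)F | intermediate
12 | potassium carbanion of 11 (not isolated) | CC[C-](C(=O)OC)P(=O)(OCC(F)(F)F)OCC(F)(F)F.[K+] | intermediate
13 | methyl (2Z,4R,6E)-2-ethyl-7-iodo-4-methylhepta-2,6-dienoate | CCC(=C/[C@H](C)C/C=C/I)/C(=O)OC | intermediate
14 | (2Z,4R,6E)-2-ethyl-7-iodo-4-methylhepta-2,6-dien-1-ol | CCC(=C/[C@H](C)C/C=C/I)/CO | intermediate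
15 | (1E,4R,5Z)-6-(bromomethyl)-1-iodo-4-methylocta-1,5-diene | CCC(=C/[C@H](C)C/C=C/I)/CBr | intermediate
16 | tributyl[(2Z,4R,6E)-2-ethyl-7-iodo-4-methylhepta-2,6-dien-1-yl]phosphonium bromide | CCC(=C/[C@H](C)C/C=C/I)/C[P+](CCCC)(CCCC)CCCC.[Br-] | intermediate
17 | (2Z)-but-2-ene-1,4-diol | OC/C=C\CO | starting material
18 | (2Z)-1,4-bis[(tert-butyldimethylsilyl)oxy]but-2-ene | CC(C)(C)[Si](C)(C)OC/C=C\CO[Si](C)(C)C(C)(C)C | intermediate
19 | 3,5-bis{[(tert-butyldimethylsilyl)oxy]methyl}-1,2,4-trioxolane (not isolated) | CC(C)(C)[Si](C)(C)OCC1OOC(CO[Si](C)(C)C(C)(C)C)O1 | intermediate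
20 | [(tert-butyldimethylsilyl)oxy]acetaldehyde | CC(C)(C)[Si](C)(C)OCC=O | intermediate
21 | (E)-but-2-ene | C/C=C/C | starting material
22 | (E)-crotylpotassium (not isolated) | C/C=C/[CH2-].[K+] | intermediate
23 | (E)-crotyldiisopinocampheylborane from (−)-Ipc2BOMe (not isolated) | C/C=C/CB([C@@H]1C[C@@H]2C[C@H]([C@H]1C)C2(C)C)[C@@H]1C[C@@H]2C[C@H]([C@H]1C)C2(C)C | intermediate
24 | (2S,3S)-1-[(tert-butyldimethylsilyl)oxy]-3-methylpent-4-en-2-ol | CC(C)(C)[Si](C)(C)OC[C@@H](O)[C@@H](C)C=C | intermediate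
25 | 3,3-dimethoxyprop-1-ene | C=CC(OC)OC | starting material
26 | tert-butyl{[(2S,3S)-2-[(1-methoxyprop-2-en-1-yl)oxy]-3-methylpent-4-en-1-yl]oxy}dimethylsilane (acetal epimers) | CC(C)(C)[Si](C)(C)OC[C@@H](OC(OC)C=C)[C@@H](C)C=C | intermediate
27 | tert-butyl{[(2S,3S)-6-methoxy-3-methyl-3,6-dihydro-2H-pyran-2-yl]methoxy}dimethylsilane (anomers) | CC(C)(C)[Si](C)(C)OC[C@H]1OC(OC)C=C[C@@H]1C | intermediate
28 | [(2S,3S)-6-methoxy-3-methyl-3,6-dihydro-2H-pyran-2-yl]methanol (anomers) | OC[C@H]1OC(OC)C=C[C@@H]1C | intermediate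
29 | (2S,3S)-6-methoxy-3-methyl-3,6-dihydro-2H-pyran-2-carbaldehyde (anomers) | O=C[C@H]1OC(OC)C=C[C@@H]1C | intermediate
30 | tributylphosphonium ylide of 16 (not isolated) | CCC(=C/[C@H](C)C/C=C/I)/[CH-][P+](CCCC)(CCCC)CCCC | intermediate
31 | (2R,3S)-2-[(1E,3Z,5R,7E)-3-ethyl-8-iodo-5-methylocta-1,3,7-trien-1-yl]-6-methoxy-3-methyl-3,6-dihydro-2H-pyran (anomers) | CCC(=C/[C@H](C)C/C=C/I)/C=C/[C@H]1OC(OC)C=C[C@@H]1C | intermediate
32 | (5S,6R)-6-[(1E,3Z,5R,7E)-3-ethyl-8-iodo-5-methylocta-1,3,7-trien-1-yl]-5-methyl-5,6-dihydro-2H-pyran-2-ol (anomers) | CCC(=C/[C@H](C)C/C=C/I)/C=C/[C@H]1OC(O)C=C[C@@H]1C | intermediate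
33 | (5S,6R)-6-[(1E,3Z,5R,7E)-3-ethyl-8-iodo-5-methylocta-1,3,7-trien-1-yl]-5-methyl-5,6-dihydro-2H-pyran-2-one | CCC(=C/[C@H](C)C/C=C/I)/C=C/[C@H]1OC(=O)C=C[C@@H]1C | intermediate
34 | 3-methylbut-2-en-1-ol | CC(C)=CCO | starting material
35 | tert-butyldimethyl[(3-methylbut-2-en-1-yl)oxy]silane | CC(C)=CCO[Si](C)(C)C(C)(C)C | intermediate
36 | (2E)-4-[(tert-butyldimethylsilyl)oxy]-2-methylbut-2-en-1-ol | C/C(CO)=C\CO[Si](C)(C)C(C)(C)C | intermediate
37 | {[(2E)-4-bromo-3-methylbut-2-en-1-yl]oxy}(tert-butyl)dimethylsilane | C/C(CBr)=C\CO[Si](C)(C)C(C)(C)C | intermediate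
38 | lithium (Z)-enolate of 2 (not isolated) | C/C=C(\[O-])N1[C@@H](Cc2ccccc2)COC1=O.[Li+] | intermediate
39 | (4S)-4-benzyl-3-[(2R,4E)-6-[(tert-butyldimethylsilyl)oxy]-2,4-dimethylhex-4-enoyl]-1,3-oxazolidin-2-one | C/C(=C\CO[Si](C)(C)C(C)(C)C)C[C@@H](C)C(=O)N1[C@@H](Cc2ccccc2)COC1=O | intermediate
40 | (2R,4E)-6-[(tert-butyldimethylsilyl)oxy]-2,4-dimethylhex-4-en-1-ol | C/C(=C\CO[Si](C)(C)C(C)(C)C)C[C@@H](C)CO | intermediate
41 | (2R,4E)-6-[(tert-butyldimethylsilyl)oxy]-2,4-dimethylhex-4-enal | C/C(=C\CO[Si](C)(C)C(C)(C)C)C[C@@H](C)C=O | intermediate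
42 | (3S,4R,5R,7E)-9-[(tert-butyldimethylsilyl)oxy]-3,5,7-trimethylnona-1,7-dien-4-ol | C=C[C@H](C)[C@H](O)[C@H](C)C/C(C)=C/CO[Si](C)(C)C(C)(C)C | intermediate
43 | (2E,5R,6R,7S)-3,5,7-trimethylnona-2,8-diene-1,6-diol | C=C[C@H](C)[C@H](O)[C@H](C)C/C(C)=C/CO | intermediate
44 | (2R,3R,4S)-1-[(2S,3S)-3-(hydroxymethyl)-2-methyloxiran-2-yl]-2,4-dimethylhex-5-en-3-ol (not isolated) | C=C[C@H](C)[C@H](O)[C@H](C)C[C@]1(C)O[C@H]1CO | intermediate
45 | (1S)-1-[(2R,4R,5R)-5-[(2S)-but-3-en-2-yl]-2,4-dimethyloxolan-2-yl]ethane-1,2-diol | C=C[C@H](C)[C@@H]1O[C@@](C)([C@@H](O)CO)C[C@H]1C | intermediate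
46 | (1S)-2-[(tert-butyldimethylsilyl)oxy]-1-[(2R,4R,5R)-5-[(2S)-but-3-en-2-yl]-2,4-dimethyloxolan-2-yl]ethan-1-ol | C=C[C@H](C)[C@@H]1O[C@@](C)([C@@H](O)CO[Si](C)(C)C(C)(C)C)C[C@H]1C | intermediate
47 | O-{(1S)-2-[(tert-butyldimethylsilyl)oxy]-1-[(2R,4R,5R)-5-[(2S)-but-3-en-2-yl]-2,4-dimethyloxolan-2-yl]ethyl} 1H-imidazole-1-carbothioate | C=C[C@H](C)[C@@H]1O[C@@](C)([C@@H](OC(=S)n2ccnc2)CO[Si](C)(C)C(C)(C)C)C[C@H]1C | intermediate
48 | tert-butyl{2-[(2R,4R,5R)-5-[(2S)-but-3-en-2-yl]-2,4-dimethyloxolan-2-yl]ethoxy}dimethylsilane | C=C[C@H](C)[C@@H]1O[C@@](C)(CCO[Si](C)(C)C(C)(C)C)C[C@H]1C | intermediate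
49 | 1,2,4-trioxolane (ozonide) of 48 (not isolated) | C[C@@H](C1OCOO1)[C@@H]1O[C@@](C)(CCO[Si](C)(C)C(C)(C)C)C[C@H]1C | intermediate
50 | (2R)-2-[(2R,3R,5R)-5-{2-[(tert-butyldimethylsilyl)oxy]ethyl}-3,5-dimethyloxolan-2-yl]propanal | O=C[C@H](C)[C@@H]1O[C@@](C)(CCO[Si](C)(C)C(C)(C)C)C[C@H]1C | intermediate
51 | (2S)-but-3-yn-2-ol | C#C[C@H](C)O | starting material
52 | (2S)-but-3-yn-2-yl methanesulfonate | C#C[C@H](C)OS(C)(=O)=O | intermediate
53 | ethyl[(M)-buta-1,2-dien-1-yl]zinc (not isolated) | CC[Zn]C([H])=[C@]=C([H])C | intermediate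
54 | (2S,3R,4R)-2-[(2R,3R,5R)-5-{2-[(tert-butyldimethylsilyl)oxy]ethyl}-3,5-dimethyloxolan-2-yl]-4-methylhex-5-yn-3-ol | C#C[C@@H](C)[C@@H](O)[C@H](C)[C@@H]1O[C@@](C)(CCO[Si](C)(C)C(C)(C)C)C[C@H]1C | intermediate
55 | triethyl{[(2R,3R,4R)-2-[(2R,3R,5R)-5-{2-[(tert-butyldimethylsilyl)oxy]ethyl}-3,5-dimethyloxolan-2-yl]-4-methylhex-5-yn-3-yl]oxy}silane | C#C[C@@H](C)[C@@H](O[Si](CC)(CC)CC)[C@H](C)[C@@H]1O[C@@](C)(CCO[Si](C)(C)C(C)(C)C)C[C@H]1C | intermediate
56 | lithium acetylide of 55 (not isolated) | [Li]C#C[C@@H](C)[C@@H](O[Si](CC)(CC)CC)[C@H](C)[C@@H]1O[C@@](C)(CCO[Si](C)(C)C(C)(C)C)C[C@H]1C | intermediate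
57 | triethyl{[(2R,3R,4R)-2-[(2R,3R,5R)-5-{2-[(tert-butyldimethylsilyl)oxy]ethyl}-3,5-dimethyloxolan-2-yl]-4-methylhept-5-yn-3-yl]oxy}silane | CC#C[C@@H](C)[C@@H](O[Si](CC)(CC)CC)[C@H](C)[C@@H]1O[C@@](C)(CCO[Si](C)(C)C(C)(C)C)C[C@H]1C | intermediate
58 | (E)-alkenylzirconocene chloride of 57 with zirconium on C14 (not isolated) | C/C(=C\[C@@H](C)[C@@H](O[Si](CC)(CC)CC)[C@H](C)[C@@H]1O[C@@](C)(CCO[Si](C)(C)C(C)(C)C)C[C@H]1C)[Zr](Cl)(C1C=CC=C1)C1C=CC=C1 | intermediate
59 | triethyl{[(2R,3R,4R,5E)-2-[(2R,3R,5R)-5-{2-[(tert-butyldimethylsilyl)oxy]ethyl}-3,5-dimethyloxolan-2-yl]-6-iodo-4-methylhept-5-en-3-yl]oxy}silane | I/C(C)=C/[C@@H](C)[C@@H](O[Si](CC)(CC)CC)[C@H](C)[C@@H]1O[C@@](C)(CCO[Si](C)(C)C(C)(C)C)C[C@H]1C | intermediate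
60 | (E)-alkenyllithium from 59 (not isolated) | [Li]/C(C)=C/[C@@H](C)[C@@H](O[Si](CC)(CC)CC)[C@H](C)[C@@H]1O[C@@](C)(CCO[Si](C)(C)C(C)(C)C)C[C@H]1C | intermediate
61 | (E)-alkenylzinc chloride from 59 (not isolated) | Cl[Zn]/C(C)=C/[C@@H](C)[C@@H](O[Si](CC)(CC)CC)[C@H](C)[C@@H]1O[C@@](C)(CCO[Si](C)(C)C(C)(C)C)C[C@H]1C | intermediate
62 | (5S,6R)-6-[(1E,3Z,5R,7E,9E,11R,12R,13R)-13-[(2R,3R,5R)-5-{2-[(tert-butyldimethylsilyl)oxy]ethyl}-3,5-dimethyloxolan-2-yl]-3-ethyl-5,9,11-trimethyl-12-[(triethylsilyl)oxy]tetradeca-1,3,7,9-tetraen-1-yl]-5-methyl-5,6-dihydro-2H-pyran-2-one | CCC(=C/[C@H](C)C/C=C/C(C)=C/[C@@H](C)[C@@H](O[Si](CC)(CC)CC)[C@H](C)[C@@H]1O[C@@](C)(CCO[Si](C)(C)C(C)(C)C)C[C@H]1C)/C=C/[C@H]1OC(=O)C=C[C@@H]1C | intermediate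
63 | (5S,6R)-6-[(1E,3Z,5R,7E,9E,11R,12R,13S)-3-ethyl-12-hydroxy-13-[(2R,3R,5R)-5-(2-hydroxyethyl)-3,5-dimethyloxolan-2-yl]-5,9,11-trimethyltetradeca-1,3,7,9-tetraen-1-yl]-5-methyl-5,6-dihydro-2H-pyran-2-one | CCC(=C/[C@H](C)C/C=C/C(C)=C/[C@@H](C)[C@@H](O)[C@H](C)[C@@H]1O[C@@](C)(CCO)C[C@H]1C)/C=C/[C@H]1OC(=O)C=C[C@@H]1C | intermediate
64 | (5S,6R)-6-[(1E,3Z,5R,7E,9E,11R,13R)-3-ethyl-5,9,11-trimethyl-13-[(2R,3R,5R)-3,5-dimethyl-5-(2-oxoethyl)oxolan-2-yl]-12-oxotetradeca-1,3,7,9-tetraen-1-yl]-5-methyl-5,6-dihydro-2H-pyran-2-one | CCC(=C/[C@H](C)C/C=C/C(C)=C/[C@@H](C)C(=O)[C@H](C)[C@@H]1O[C@@](C)(CC=O)C[C@H]1C)/C=C/[C@H]1OC(=O)C=C[C@@H]1C | target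

## Step count and risks

Total step count: 41.
Longest linear sequence: 20 steps (steps 21–33 and 35–41, from 34 to 64).

Steps most likely to fail:

Step 27 (mismatched crotylboration). If the tartrate boronate cannot override the Felkin bias of 41, the anti,anti isomer will not be the major product. The fallback replaces the crotyl transfer by a Marshall propargylation, in which the configuration of the new methyl-bearing carbon is fixed by the axial chirality of the reagent. It sets out from 41. Commercial (2R)-but-3-yn-2-ol is mesylated (MsCl, Et3N, CH2Cl2, −78 °C) to (2R)-but-3-yn-2-yl methanesulfonate F1. With Pd(OAc)2, PPh3 and Et2Zn in THF at −78 → −20 °C, F1 gives ethyl[(P)-buta-1,2-dien-1-yl]zinc F2 in the flask. F2 adds to 41 through the cyclic transition state to give the anti homopropargylic alcohol (3S,4R,5R,7E)-9-[(tert-butyldimethylsilyl)oxy]-3,5,7-trimethylnon-7-en-1-yn-4-ol F3. Semihydrogenation of the terminal alkyne of F3 (H2, Pd on CaCO3 poisoned with Pb(OAc)2, quinoline, EtOAc, rt) returns to the route at 42.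

Step 38 (regioselective hydrozirconation of the hindered methylalkyne). If zirconium does not settle cleanly on C14 or the addition stalls, the fallback sets out from 57 and uses palladium-catalysed syn-hydrostannation (Bu3SnH, Pd(PPh3)2Cl2, THF, rt), which places tin on the less hindered C14 to give the (E)-alkenyltributylstannane F4. Iododestannylation with I2 in CH2Cl2 at 0 °C then returns to the route at 59.

Step 39 (fragment union). If the iodine–lithium exchange or the zinc coupling gives reduction or homocoupling, the fallback is a Stille coupling that needs no organolithium. It sets out from 59, which is stannylated with Me3SnSnMe3 and Pd(PPh3)4 in toluene at 80 °C to give the (E)-alkenyltrimethylstannane F5. F5 is coupled with 33 using Pd2(dba)3, AsPh3 and CuI in DMF at rt, returning to the route at 62.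

## Further compounds

F1 | step 27 | (2R)-but-3-yn-2-yl methanesulfonate | C#C[C@@H](C)OS(C)(=O)=O
F2 | step 27 | ethyl[(P)-buta-1,2-dien-1-yl]zinc | CC[Zn]C([H])=[C@@]=C([H])C
F3 | step 27 | (3S,4R,5R,7E)-9-[(tert-butyldimethylsilyl)oxy]-3,5,7-trimethylnon-7-en-1-yn-4-ol | C#C[C@H](C)[C@H](O)[C@H](C)C/C(C)=C/CO[Si](C)(C)C(C)(C)C
F4 | step 38 | tributyl[(2E,4R,5R,6R)-6-[(2R,3R,5R)-5-{2-[(tert-butyldimethylsilyl)oxy]ethyl}-3,5-dimethyloxolan-2-yl]-4-methyl-5-[(triethylsilyl)oxy]hept-2-en-2-yl]stannane | C/C(=C\[C@@H](C)[C@@H](O[Si](CC)(CC)CC)[C@H](C)[C@@H]1O[C@@](C)(CCO[Si](C)(C)C(C)(C)C)C[C@H]1C)[Sn](CCCC)(CCCC)CCCC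
F5 | step 39 | trimethyl[(2E,4R,5R,6R)-6-[(2R,3R,5R)-5-{2-[(tert-butyldimethylsilyl)oxy]ethyl}-3,5-dimethyloxolan-2-yl]-4-methyl-5-[(triethylsilyl)oxy]hept-2-en-2-yl]stannane | C/C(=C\[C@@H](C)[C@@H](O[Si](CC)(CC)CC)[C@H](C)[C@@H]1O[C@@](C)(CCO[Si](C)(C)C(C)(C)C)C[C@H]1C)[Sn](C)(C)C
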